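**Direct plan and its weak points**

A direct plan would take the C-prenylated acetophenone A1, cap its two ortho-hydroxyls with two different acetals (A2), condense A2 with O-protected isovanillin A3 to chalcone A4, epoxidise A4 asymmetrically to epoxy ketone A5, and close ring C by letting the unmasked phenol open the epoxide before a warm acidic deprotection.
- Differentiation of the two hydroxyls of A1 (A1 → A2) would be weak: both are chelated to the same carbonyl and differ only by the neighbouring prenyl group, yet this selectivity alone decides 6- versus 8-prenyl, and the two steps build nothing.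
- Asymmetric nucleophilic epoxidation of A4 would be weak: a 2′,6′-dioxygenated chalcone is twisted out of conjugation, so rate and face control are poorly secured.
- Acid-triggered closure of ring C at the p-methoxybenzylic epoxide carbon of A5, run together with the acetal cleavage, would be weak: ionisation erodes the inversion at C2, methanol and 5-exo attack compete, and the acid meets the o-prenylphenol.

**Retrosynthetic overview**

- C3–O is made last: the target comes from a (2S)-flavanone by oxidation of its enol ether anti to the C2 aryl group.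
- Key cut C2–C1′: the flavanone comes from 5-hydroxy-7-methoxy-6-prenylchromone and (3-hydroxy-4-methoxyphenyl)boronic acid by catalytic asymmetric 1,4-arylation. C2 is p-methoxybenzylic and bound to O1, so it is created by C–C bond formation on the flat pyranone; the O1–C2 bond is never made or broken at a stereocentre and no epoxide is involved.
- The chromone comes from symmetric 2,6-dihydroxy-4-methoxyacetophenone. The five prenyl carbons are parked on O5 as a tertiary propargyl ether (an O5–C bond that is absent from the target), the only other hydroxyl closes ring C, and a [3,3] shift moves the group from O5 to C6, the one free ortho carbon.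
- Ring order: ring A (bought), then ring C, then ring B attached; no acetal protecting groups and no warm acid on the o-prenylphenol.

Key step: step 4

Assumption: the sense of induction of the (S)-biaryl bisphosphine is taken from the parent chromone and cyclohexenone cases (aryl delivered to the face that gives (2S)-flavanones); should the prenylated substrate respond in the opposite sense, the (R)-ligand would be used.

**Route**

Step 1
Reactants: 1 1-(2,6-dihydroxy-4-methoxyphenyl)ethan-1-one; 2 3-chloro-3-methylbut-1-yne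
Product: 3 1-{2-hydroxy-4-methoxy-6-[(2-methylbut-3-yn-2-yl)oxy]phenyl}ethan-1-one
Conditions: 2 (1.2 equiv), K2CO3, KI (cat.), CuI (cat.), acetone, 50 °C
Reagents that add atoms: 3-chloro-3-methylbut-1-yne (2), C#CC(C)(C)Cl
Why: Copper-catalysed O-alkylation of a phenol with a tertiary propargylic chloride; the two hydroxyls of 1 are equivalent, so only one mono-ether exists, and the remaining OH is locked in the hydrogen bond to the acetyl group, which should stop a second alkylation.

Step 2
Reactants: 3 1-{2-hydroxy-4-methoxy-6-[(2-methylbut-3-yn-2-yl)oxy]phenyl}ethan-1-one; 4 N,N-dimethylformamide dimethyl acetal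
Product: 6 7-methoxy-5-[(2-methylbut-3-yn-2-yl)oxy]-4H-chromen-4-one, via enaminone 5 (not isolated)
Conditions: 4 (2.5 equiv), toluene, 85 °C; evaporate; AcOH, 60 °C
Reagents that add atoms: N,N-dimethylformamide dimethyl acetal (4), COC(OC)N(C)C
Why: Enaminone formation at the acetyl methyl group, then acid-promoted addition–elimination of the single free phenol (chromone synthesis from a 2-hydroxyaryl enaminone); the ether oxygen cannot take part and so becomes O5 without any selectivity question, and the temperature stays below that of a propargyl Claisen shift.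

Step 3
Reactants: 6 7-methoxy-5-[(2-methylbut-3-yn-2-yl)oxy]-4H-chromen-4-one
Product: 8 5-hydroxy-7-methoxy-6-(3-methylbut-2-en-1-yl)-4H-chromen-4-one, via allyl ether 7 (not isolated)
Conditions: H2 (1 atm), Pd/CaCO3 poisoned with Pb(OAc)2 (Lindlar catalyst), quinoline, EtOAc, rt; filter; toluene, 110 °C
Reagents that add atoms: none
Why: Lindlar semi-hydrogenation of the terminal alkyne, then aromatic Claisen rearrangement of the 1,1-dimethylallyl aryl ether; the [3,3] shift can deliver the allyl terminus only to C6, the one free carbon ortho to O5 (C4a is the ring fusion), and it turns the tertiary ether into the linear prenyl group while freeing the chelated 5-OH.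

Step 4
Reactants: 8 5-hydroxy-7-methoxy-6-(3-methylbut-2-en-1-yl)-4H-chromen-4-one; 9 (3-hydroxy-4-methoxyphenyl)boronic acid
Product: 10 (2S)-5-hydroxy-2-(3-hydroxy-4-methoxyphenyl)-7-methoxy-6-(3-methylbut-2-en-1-yl)-2,3-dihydro-4H-chromen-4-one
Conditions: 9 (3 equiv), [RhCl(C2H4)2]2 (1.5 mol %), (S)-6,6′-dimethoxy-2,2′-bis[bis(3,4,5-trifluorophenyl)phosphino]-1,1′-biphenyl (3.3 mol %), aq. KOH (0.2 equiv), toluene/H2O, 30 °C
Reagents that add atoms: (3-hydroxy-4-methoxyphenyl)boronic acid (9), COc1ccc(B(O)O)cc1O
Why: Rhodium-catalysed asymmetric 1,4-addition of an arylboronic acid to a chromone (Hayashi–Miyaura reaction): transmetalation gives an aryl–rhodium species, the C2=C3 bond inserts with the aryl group going to C2, and the rhodium enolate is hydrolysed to the ketone. The reaction type is established for chromones, 5,7-dioxygenated ones included, and should give the flavanone in high enantiomeric purity. No ring is closed: the step joins ring B to the finished benzopyranone (rings A and C) through the C2–C1′ bond. The new stereocentre C2 is controlled by the chiral bisphosphine, which differentiates the two faces of the flat pyranone; C3 is not yet stereogenic. The step needs 1,4- over 1,2-addition (secured by the electron-poor ligand at near room temperature and by the vinylogous-ester carbonyl chelated to 5-OH), an untouched prenyl alkene (aryl–rhodium species do not insert unactivated trisubstituted alkenes) and tolerance of two free phenols (aqueous boronic acid conditions). Because O1–C2 is not touched and no enolate is held under base, the configuration should not erode.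

Step 5
Reactants: 10 (2S)-5-hydroxy-2-(3-hydroxy-4-methoxyphenyl)-7-methoxy-6-(3-methylbut-2-en-1-yl)-2,3-dihydro-4H-chromen-4-one; 11 dimethyldioxirane
Product: 14 (2R,3R)-3,5-dihydroxy-2-(3-hydroxy-4-methoxyphenyl)-7-methoxy-6-(3-methylbut-2-en-1-yl)-2,3-dihydro-4H-chromen-4-one, via silyl enol ether 12 (not isolated), via siloxy epoxide 13 (not isolated)
Conditions: TMSOTf (3.5 equiv), Et3N (5 equiv), CH2Cl2, 0 °C; evaporate, pentane, filter; 11 (1.05 equiv, fresh acetone solution), CH2Cl2, −78 °C; 0.5 M HCl, THF, 0 °C
Reagents that add atoms: dimethyldioxirane (11), CC1(C)OO1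
Why: Soft enolisation (silyl triflate and amine, so no free enolate and no base-induced opening of ring C) followed by Rubottom oxidation: the dioxirane should epoxidise the electron-rich silyl enol ether at −78 °C far faster than the prenyl alkene and on the face anti to the C2 aryl group, which sets C3 as R (2,3-trans, also the thermodynamic arrangement) by relay from C2, and cold dilute acid opens the siloxy epoxide and removes the three trimethylsilyl groups, which stem from TMSOTf.

**Compound list**

1 | 1-(2,6-dihydroxy-4-methoxyphenyl)ethan-1-one | CC(=O)c1c(O)cc(OC)cc1O | starting material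
2 | 3-chloro-3-methylbut-1-yne | C#CC(C)(C)Cl | starting material
3 | 1-{2-hydroxy-4-methoxy-6-[(2-methylbut-3-yn-2-yl)oxy]phenyl}ethan-1-one | CC(=O)c1c(O)cc(OC)cc1OC(C)(C)C#C | intermediate
4 | N,N-dimethylformamide dimethyl acetal | COC(OC)N(C)C | starting material
5 | (2E)-3-(dimethylamino)-1-{2-hydroxy-4-methoxy-6-[(2-methylbut-3-yn-2-yl)oxy]phenyl}prop-2-en-1-one | CN(C)/C=C/C(=O)c1c(O)cc(OC)cc1OC(C)(C)C#C | intermediate
6 | 7-methoxy-5-[(2-methylbut-3-yn-2-yl)oxy]-4H-chromen-4-one | O=c1ccoc2cc(OC)cc(OC(C)(C)C#C)c12 | intermediate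
7 | 7-methoxy-5-[(2-methylbut-3-en-2-yl)oxy]-4H-chromen-4-one | O=c1ccoc2cc(OC)cc(OC(C)(C)C=C)c12 | intermediate
8 | 5-hydroxy-7-methoxy-6-(3-methylbut-2-en-1-yl)-4H-chromen-4-one | O=c1ccoc2cc(OC)c(CC=C(C)C)c(O)c12 | intermediate
9 | (3-hydroxy-4-methoxyphenyl)boronic acid | COc1ccc(B(O)O)cc1O | starting material
10 | (2S)-5-hydroxy-2-(3-hydroxy-4-methoxyphenyl)-7-methoxy-6-(3-methylbut-2-en-1-yl)-2,3-dihydro-4H-chromen-4-one | COc1ccc([C@H]2Oc3cc(OC)c(CC=C(C)C)c(O)c3C(=O)C2)cc1O | intermediate
11 | dimethyldioxirane (reagent, freshly prepared from acetone and KHSO5) | CC1(C)OO1 | starting material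
12 | (2S)-7-methoxy-2-{4-methoxy-3-[(trimethylsilyl)oxy]phenyl}-6-(3-methylbut-2-en-1-yl)-4,5-bis[(trimethylsilyl)oxy]-2H-chromene | COc1ccc([C@H]2Oc3cc(OC)c(CC=C(C)C)c(O[Si](C)(C)C)c3C(O[Si](C)(C)C)=C2)cc1O[Si](C)(C)C | intermediate
13 | (2R,3R,4R)-3,4-epoxy-7-methoxy-2-{4-methoxy-3-[(trimethylsilyl)oxy]phenyl}-6-(3-methylbut-2-en-1-yl)-4,5-bis[(trimethylsilyl)oxy]-3,4-dihydro-2H-chromene (oxirane oxygen anti to the C2 aryl group) | COc1ccc([C@H]2Oc3cc(OC)c(CC=C(C)C)c(O[Si](C)(C)C)c3[C@]4(O[Si](C)(C)C)O[C@H]24)cc1O[Si](C)(C)C | intermediate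
14 | (2R,3R)-3,5-dihydroxy-2-(3-hydroxy-4-methoxyphenyl)-7-methoxy-6-(3-methylbut-2-en-1-yl)-2,3-dihydro-4H-chromen-4-one | COc1ccc([C@H]2Oc3cc(OC)c(CC=C(C)C)c(O)c3C(=O)[C@@H]2O)cc1O | target

**Step count and risks**

Total steps: 5. Longest linear sequence: 5 (1 → 3 → 6 → 8 → 10 → 14).

Steps most likely to fail:

Step 5. The dioxirane may also epoxidise the prenyl alkene, or the silyl triflate may ionise the p-methoxybenzylic C2–O1 bond during enolisation and erode C2. The fallback sets out from 10 and comes back at 14; it delivers the oxygen to a metal enolate with an N-sulfonyloxaziridine, a reagent class that leaves isolated alkenes alone. The two phenols of 10 would be silylated (TBSOTf, 2,6-lutidine, CH2Cl2, −78 °C) to (2S)-5-[(tert-butyldimethylsilyl)oxy]-2-{3-[(tert-butyldimethylsilyl)oxy]-4-methoxyphenyl}-7-methoxy-6-(3-methylbut-2-en-1-yl)-2,3-dihydro-4H-chromen-4-one F1. Its potassium enolate (KN(SiMe3)2, THF, −78 °C) would be hydroxylated with 3-phenyl-2-(phenylsulfonyl)oxaziridine anti to the C2 aryl group to give (2R,3R)-5-[(tert-butyldimethylsilyl)oxy]-2-{3-[(tert-butyldimethylsilyl)oxy]-4-methoxyphenyl}-3-hydroxy-7-methoxy-6-(3-methylbut-2-en-1-yl)-2,3-dihydro-4H-chromen-4-one F2. HF·pyridine in THF would then remove both silyl groups and give 14.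

Step 4. Insertion may be slow because the acidic, chelated 5-OH is partly deprotonated by the aqueous base, so that protodeboronation of the electron-rich boronic acid and 1,2-addition to the product ketone overtake the 1,4-addition. The fallback sets out from 7 and comes back at 10; it reverses the order of the two skeletal events so that the arylation meets a phenol-free 5-alkoxychromone. Step 3 would be stopped after the hydrogenation and 7 isolated without heating. Arylation of 7 with 9 under the catalyst of step 4 would give (2S)-2-(3-hydroxy-4-methoxyphenyl)-7-methoxy-5-[(2-methylbut-3-en-2-yl)oxy]-2,3-dihydro-4H-chromen-4-one F3. Heating F3 in toluene at 110 °C would bring about the same [3,3] shift to C6 and give 10.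

Step 3. The vinyl group may be over-reduced, the tertiary allyl group may be lost as isoprene on heating, or a second (Cope) shift may carry the group on towards C8. The fallback sets out from 1 and comes back at 8; it attaches the prenyl group by cross-coupling instead of a sigmatropic shift. 1 would be taken with 4 (toluene, 85 °C) to (2E)-1-(2,6-dihydroxy-4-methoxyphenyl)-3-(dimethylamino)prop-2-en-1-one F4 and then (AcOH, 60 °C) to 5-hydroxy-7-methoxy-4H-chromen-4-one F5. Iodination ortho to the free 5-OH with benzyltrimethylammonium dichloroiodate and CaCO3 in CH2Cl2/MeOH would give 5-hydroxy-6-iodo-7-methoxy-4H-chromen-4-one F6. A Stille coupling of F6 with tributyl(3-methylbut-2-en-1-yl)stannane (Pd(PPh3)4, DMF, 90 °C) would give 8.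

Further compounds
F1 | step 5 | (2S)-5-[(tert-butyldimethylsilyl)oxy]-2-{3-[(tert-butyldimethylsilyl)oxy]-4-methoxyphenyl}-7-methoxy-6-(3-methylbut-2-en-1-yl)-2,3-dihydro-4H-chromen-4-one | COc1ccc([C@H]2Oc3cc(OC)c(CC=C(C)C)c(O[Si](C)(C)C(C)(C)C)c3C(=O)C2)cc1O[Si](C)(C)C(C)(C)C
F2 | step 5 | (2R,3R)-5-[(tert-butyldimethylsilyl)oxy]-2-{3-[(tert-butyldimethylsilyl)oxy]-4-methoxyphenyl}-3-hydroxy-7-methoxy-6-(3-methylbut-2-en-1-yl)-2,3-dihydro-4H-chromen-4-one | COc1ccc([C@H]2Oc3cc(OC)c(CC=C(C)C)c(O[Si](C)(C)C(C)(C)C)c3C(=O)[C@@H]2O)cc1O[Si](C)(C)C(C)(C)C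
F3 | step 4 | (2S)-2-(3-hydroxy-4-methoxyphenyl)-7-methoxy-5-[(2-methylbut-3-en-2-yl)oxy]-2,3-dihydro-4H-chromen-4-one | COc1ccc([C@H]2Oc3cc(OC)cc(OC(C)(C)C=C)c3C(=O)C2)cc1O
F4 | step 3 | (2E)-1-(2,6-dihydroxy-4-methoxyphenyl)-3-(dimethylamino)prop-2-en-1-one | CN(C)/C=C/C(=O)c1c(O)cc(OC)cc1O
F5 | step 3 | 5-hydroxy-7-methoxy-4H-chromen-4-one | O=c1ccoc2cc(OC)cc(O)c12
F6 | step 3 | 5-hydroxy-6-iodo-7-methoxy-4H-chromen-4-one | O=c1ccoc2cc(OC)c(I)c(O)c12
A1 | direct plan | 1-[2,6-dihydroxy-4-methoxy-3-(3-methylbut-2-en-1-yl)phenyl]ethan-1-one | CC(=O)c1c(O)cc(OC)c(CC=C(C)C)c1O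
A2 | direct plan | 1-[6-(1-ethoxyethoxy)-4-methoxy-2-(methoxymethoxy)-3-(3-methylbut-2-en-1-yl)phenyl]ethan-1-one | CC(=O)c1c(OC(C)OCC)cc(OC)c(CC=C(C)C)c1OCOC
A3 | direct plan | 4-methoxy-3-(methoxymethoxy)benzaldehyde | COCOc1cc(C=O)ccc1OC
A4 | direct plan | (2E)-1-[6-(1-ethoxyethoxy)-4-methoxy-2-(methoxymethoxy)-3-(3-methylbut-2-en-1-yl)phenyl]-3-[4-methoxy-3-(methoxymethoxy)phenyl]prop-2-en-1-one | CCOC(C)Oc1cc(OC)c(CC=C(C)C)c(OCOC)c1C(=O)/C=C/c1ccc(OC)c(OCOC)c1
A5 | direct plan | [6-(1-ethoxyethoxy)-4-methoxy-2-(methoxymethoxy)-3-(3-methylbut-2-en-1-yl)phenyl]{(2R,3S)-3-[4-methoxy-3-(methoxymethoxy)phenyl]oxiran-2-yl}methanone | CCOC(C)Oc1cc(OC)c(CC=C(C)C)c(OCOC)c1C(=O)[C@@H]2O[C@H]2c3ccc(OC)c(OCOC)c3
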